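The readings were computed for an exercise; the scatter is artificial.

If reagent, the gas in solution, is fed at a rate proportional to its gap below saturation and used at a rate proportional to catalyst times [reagent], then in balance the order in catalyst equals [reagent] over saturation.

| flask | starting material | second substrate | gas | free catalyst | remark |
|---|---|---|---|---|---|
| Thursday's | 10 mM | 5 mM | 4.8 mM (held) | 0.25 mM | the very flask that is asked about, followed so far |
| Saturday's | 10 mM | 7.5 mM | 4.8 mM (held) | 0.25 mM | run made earlier |
| flask | 10 mM | 5.00 mM | 4.8 mM (held) | 0.25 mM |  |

| run | time / min | target / % |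
|---|---|---|
| Thursday's | 6.00 | 1.7 |
| Thursday's | 12.0 | 3.6 |
| Thursday's | 20.0 | 6.2 |
| Thursday's | 25.0 | 10.2 |
| Saturday's | 6.00 | 1.1 |
| Saturday's | 12.0 | 2.6 |
| Saturday's | 20.0 | 5.9 |
| Saturday's | 25.0 | 8.5 |

(standard deviation of a reading: 1 percentage point)

- apparent order in second substrate when 30% of the starting material are converted (percent change of the rate of making target for one percent more second substrate charged)
- apparent order in free catalyst when 30% of the starting material are converted (percent change of the rate of making target for one percent more free catalyst charged)

The readings do not give [reagent], so my own reckoning takes the midpoint 2.40 mM below the saturation of 4.8 mM. This gives the reagent fraction, [reagent] over saturation, as 0.500, and hence an order in free catalyst near that value. At 25.0 min, Saturday's run, with more second substrate, read 8.5% of target against 10.2% in Thursday's, a gap of 1.7 percentage points with a scatter of 1 point on each reading, so I put the order in second substrate slightly below zero, without much confidence.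

The forecast gave −0.1 for second substrate and 0.9 for free catalyst, noting "Catalyst order is a guess".

The flask gives −0.14 for second substrate and 0.59 for free catalyst.

    starting material + free catalyst ⇌ catalyst intermediate A (K = 25000 L mol⁻¹, k = 2.60 L mol⁻¹ s⁻¹)
    gas ⇌ reagent, rate k2*(csat - [reagent]) (kL = 5.10 × 10⁻⁴ s⁻¹)
    reagent + catalyst intermediate B → free catalyst + second product (k = 2.30 L mol⁻¹ s⁻¹)
    second substrate + free catalyst ⇌ catalyst intermediate B (K = 270 L mol⁻¹, k = 1.70 L mol⁻¹ s⁻¹)
    reagent + catalyst intermediate A → free catalyst + target (k = 2.90 L mol⁻¹ s⁻¹)

At 1.00 h the flask makes reagent 1.08 times as fast as it uses it, which is close to the balance the rule assumes. There [reagent] stands at 2.25 mM, a reagent fraction of 0.469 against the 0.500 taken beforehand, while the order of 0.59 belongs to 30% conversion, reached at 0.950 h.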